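**Plan**

1. Retrosynthesis: the C11=C12 bond is cut (Wittig) into a furanoid C15 hydroxy aldehyde and a C25 polyenyl phosphonium salt. The salt is cut at C11'=C12' into the C10 dialdehyde and a pseudoionone-derived C15 salt, and the aldehyde at C9=C10 (Wittig on a C9 methyl ketone).
2. Enabling feature (carotenoid numbering): in the 2,5-dihydrofuran the atoms C5–O–C8 are a carbonyl ylide and C6=C7 is an alkyne. The C5 methyl (C18) and C9 are cis on that ring, so they can be tied as a lactone C18–O–C9(=O), and one cycloaddition then cuts C5–C6, C7–C8 and O–C8.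
3. Forward: the chloroalkyne and malonate give the gem-dimethyl ynal, which is allylated and elaborated to an acyclic keto diazo ester. The key step closes lactone, cyclohexane and dihydrofuran together. The lactone is then opened to the C9 Weinreb amide and methyl ketone, C9=C10 is installed, C18–OH is reduced to CH3, and the C15 aldehyde is joined to the C25 ylide.
4. Stereochemistry: C3 comes from a Brown allylation and is carried as the 3R epimer, whose equatorial silyloxy group relays C5 (R) and C8 (S). The lactone bridge forces C18 and C9 cis. C3 is then inverted by oxidation and equatorial hydride delivery. The E-alkenes come from a stabilised ylide and thermal equilibration.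

Key step: step 10

Remark on the chemistry: in the only chair open to the fused cyclohexane the C18 arm is axial and the ring oxygen equatorial, so the 3-hydroxyl of the target (cis to C18) is axial. A chair-like cycloaddition with an equatorial silyloxy group therefore gives the 3-epimer, and for this reason C3 enters the key step as the (R)-carbinol and is inverted in steps 16 to 18.

Remark on the chemistry: pseudoionone and the C10 dialdehyde are used as the all-E isomers drawn.

**Route**

Step 1
Reactants: 1 3-chloro-3-methylbut-1-yne; 2 diethyl malonate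
Product: 3 diethyl 2-(2-methylbut-3-yn-2-yl)propanedioate
Conditions: NaOEt, EtOH, 0 °C to rt, 2 in excess
Reagents that add atoms: none
Why: base-induced loss of chloride from the tertiary propargylic chloride gives a zwitterion/vinylidene carbene that the malonate anion should capture at the tertiary carbon (propargylic alkylation of malonate), the known entry to 1,1-dimethylpropargyl malonates.

Step 2
Reactants: 3 diethyl 2-(2-methylbut-3-yn-2-yl)propanedioate
Product: 4 ethyl 3,3-dimethylpent-4-ynoate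
Conditions: LiCl, H2O, DMSO, 150 °C
Reagents that add atoms: none
Why: Krapcho dealkoxycarbonylation should remove one ester of the monosubstituted malonate as CO2 and ethanol without touching the alkyne or the quaternary carbon.

Step 3
Reactants: 4 ethyl 3,3-dimethylpent-4-ynoate
Product: 5 3,3-dimethylpent-4-ynal
Conditions: i-Bu2AlH, CH2Cl2, −78 °C; then MeOH, dilute aq. HCl
Reagents that add atoms: none
Why: partial ester reduction at −78 °C should stop at the aluminium hemiacetal, which releases the aldehyde on work-up, and the alkyne is not hydroaluminated at this temperature.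

Step 4
Reactants: 5 3,3-dimethylpent-4-ynal
Product: 6 (4S)-6,6-dimethyloct-1-en-7-yn-4-ol
Conditions: (−)-Ipc2B(allyl), Et2O, −78 °C; then NaOH, H2O2
Reagents that add atoms: (−)-B-allyldiisopinocampheylborane, C=CCB([C@@H]1C[C@@H]2C[C@H]([C@H]1C)C2(C)C)[C@@H]1C[C@@H]2C[C@H]([C@H]1C)C2(C)C
Why: Brown allylation through a closed chair transition state should deliver the allyl group to the Si face of the unhindered aldehyde, setting the carbinol centre (the later C3) as S.

Step 5
Reactants: 6 (4S)-6,6-dimethyloct-1-en-7-yn-4-ol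
Product: 7 tert-butyl{[(4S)-6,6-dimethyloct-1-en-7-yn-4-yl]oxy}dimethylsilane
Conditions: TBSCl, imidazole, DMF, rt
Reagents that add atoms: tert-butyldimethylsilyl chloride, CC(C)(C)[Si](C)(C)Cl
Why: standard silylation of a secondary alcohol gives an ether that is stable to every step up to step 16 and bulky enough to act as the stereocontrol element of the key step.

Step 6
Reactants: 7 tert-butyl{[(4S)-6,6-dimethyloct-1-en-7-yn-4-yl]oxy}dimethylsilane
Product: 8 (4R)-4-(tert-butyldimethylsilyloxy)-6,6-dimethyloct-7-yne-1,2-diol (both C2 epimers)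
Conditions: OsO4 (2 mol %), NMO, acetone/H2O, rt
Reagents that add atoms: N-methylmorpholine N-oxide, C[N+]1([O-])CCOCC1; water, O
Why: catalytic osmium dihydroxylation should take the terminal alkene much faster than the alkyne, and the new carbinol centre, formed without control, is removed again in step 8.

Step 7
Reactants: 8 (4R)-4-(tert-butyldimethylsilyloxy)-6,6-dimethyloct-7-yne-1,2-diol
Product: 9 (4R)-4-(tert-butyldimethylsilyloxy)-2-hydroxy-6,6-dimethyloct-7-yn-1-yl bromoacetate (both C2 epimers)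
Conditions: BrCH2COBr, 2,4,6-collidine, CH2Cl2, −78 °C
Reagents that add atoms: bromoacetyl bromide, BrCC(Br)=O
Why: acylation with one equivalent of acid bromide and a hindered pyridine base at low temperature should select the primary over the secondary hydroxyl.

Step 8
Reactants: 9 (4R)-4-(tert-butyldimethylsilyloxy)-2-hydroxy-6,6-dimethyloct-7-yn-1-yl bromoacetate
Product: 10 (4R)-4-(tert-butyldimethylsilyloxy)-6,6-dimethyl-2-oxooct-7-yn-1-yl bromoacetate
Conditions: Dess–Martin periodinane, CH2Cl2, rt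
Reagents that add atoms: none
Why: Dess–Martin oxidation of the secondary alcohol under near-neutral conditions should give the C5 ketone without acyl migration or loss of the β-silyloxy group.

Step 9
Reactants: 10 (4R)-4-(tert-butyldimethylsilyloxy)-6,6-dimethyl-2-oxooct-7-yn-1-yl bromoacetate
Product: 11 (4R)-4-(tert-butyldimethylsilyloxy)-6,6-dimethyl-2-oxooct-7-yn-1-yl diazoacetate
Conditions: TsNHNHTs, DBU, THF, 0 °C, short reaction time
Reagents that add atoms: N,N'-ditosylhydrazine, Cc1ccc(cc1)S(=O)(=O)NNS(=O)(=O)c1ccc(C)cc1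
Why: the bromoacetate should alkylate the sulfonylhydrazide anion and DBU then expels two sulfinates (diazo synthesis from a bromoacetate), which avoids acylating with a preformed diazo acid derivative.

Step 10
Reactants: 11 (4R)-4-(tert-butyldimethylsilyloxy)-6,6-dimethyl-2-oxooct-7-yn-1-yl diazoacetate
Product: 13 oxa-bridged tricyclic lactone, 3-(tert-butyldimethylsilyloxy)-5,5-dimethyl-10,12-dioxatricyclo[6.3.1.0(1,6)]dodec-6-en-9-one with the carotenoid centres 3R,5R,8S, via cyclic carbonyl ylide 12 (not isolated)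
Conditions: Rh2(OAc)4 (2 mol %), CH2Cl2, 40 °C, slow addition of 11 at high dilution
Reagents that add atoms: none
Why: Rh2(OAc)4 should take N2 from the diazo ester, and the electrophilic carbene carbon C8 is then captured by a lone pair of the C5 ketone oxygen once the ester has turned into its s-cis form, closing the six-membered cyclic carbonyl ylide 12 (C5, O, C8, C9, ester O, C18); no C–H bond lies at five-ring distance, so insertion should not compete, and slow addition keeps carbene dimerisation down. The ylide then adds suprafacially as a 1,3-dipole across the tethered terminal alkyne to form C5–C6 and C7–C8, the closest known reaction type being the tandem carbonyl ylide formation and intramolecular dipolar cycloaddition of diazo ketones that carry an alkyne. The cyclohexane closes in a 6-exo-dig sense, helped by the gem-dimethyl group, the 2,5-dihydrofuran is the five-membered ring of the cycloaddition itself, and the four-atom tether fixes the regiochemistry. C5 and C8 are the new stereocentres: their relative configuration is dictated by the three-atom lactone bridge, which can span only one face of the dihydrofuran and so holds C18 and C9 cis as in the target. Their absolute configuration is relayed from C3, because in the chair-like tether the silyloxy group stays equatorial (an axial one would meet the axial C1 methyl and the C18 arm), and with C18 axial and the oxygen bridge equatorial on the new cyclohexane this puts the silyloxy group cis to the oxygen bridge, so that the (R)-carbinol should give 5R,8S. The step therefore needs facial selectivity, secured by the C3 substituent together with the gem-dimethyl group, and chemoselectivity for ylide formation, secured by the absence of reachable C–H or π sites next to the carbene.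

Step 11
Reactants: 13 oxa-bridged tricyclic lactone (3R,5R,8S)
Product: 14 (2S,6R,7aR)-6-(tert-butyldimethylsilyloxy)-7a-(hydroxymethyl)-N-methoxy-N,4,4-trimethyl-2,4,5,6,7,7a-hexahydro-1-benzofuran-2-carboxamide
Conditions: MeNH(OMe)·HCl, AlMe3, CH2Cl2, 0 °C to rt
Reagents that add atoms: N,O-dimethylhydroxylamine hydrochloride, CNOC.Cl
Why: aminolysis of the strained lactone by the aluminium amide (Weinreb amide formation) should free the C18 carbinol under non-basic conditions that cannot epimerise C8.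

Step 12
Reactants: 14 Weinreb amide
Product: 15 1-[(2S,6R,7aR)-6-(tert-butyldimethylsilyloxy)-7a-(hydroxymethyl)-4,4-dimethyl-2,4,5,6,7,7a-hexahydro-1-benzofuran-2-yl]ethan-1-one (may rest partly as its bridged hemiketal)
Conditions: MeMgBr (excess), THF, −20 to 0 °C
Reagents that add atoms: methylmagnesium bromide, C[Mg]Br
Why: in the Weinreb ketone synthesis the chelated tetrahedral adduct should persist until work-up, so the C9 methyl ketone (C19 installed) is released only after the base is gone and C8 is not enolised.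

Step 13
Reactants: 15 methyl ketone
Product: 16 ethyl (2E)-3-[(2S,6R,7aR)-6-(tert-butyldimethylsilyloxy)-7a-(hydroxymethyl)-4,4-dimethyl-2,4,5,6,7,7a-hexahydro-1-benzofuran-2-yl]but-2-enoate
Conditions: Ph3P=CHCO2Et, toluene, 90 °C
Reagents that add atoms: ethyl (triphenylphosphoranylidene)acetate, CCOC(=O)C=P(c1ccccc1)(c1ccccc1)c1ccccc1
Why: Wittig olefination of an α-alkoxy methyl ketone with a stabilised ylide should give the E-enoate (ester anti to the ring carbon), and the nearly neutral ylide cannot deprotonate the allylic α-oxy C8–H.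

Step 14
Reactants: 16 hydroxy enoate
Product: 17 ethyl (2E)-3-[(2S,6R,7aR)-6-(tert-butyldimethylsilyloxy)-4,4-dimethyl-7a-{[(trifluoromethanesulfonyl)oxy]methyl}-2,4,5,6,7,7a-hexahydro-1-benzofuran-2-yl]but-2-enoate (used crude at once)
Conditions: Tf2O, pyridine, CH2Cl2, −78 to −30 °C
Reagents that add atoms: trifluoromethanesulfonic anhydride, O=S(=O)(OS(=O)(=O)C(F)(F)F)C(F)(F)F
Why: triflation of the only free hydroxyl activates the neopentyl C18 carbon, and the C3 silyloxy group, being trans to C18 in this series, cannot displace the triflate.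

Step 15
Reactants: 17 triflate
Product: 18 (2E)-3-[(2S,6R,7aR)-6-(tert-butyldimethylsilyloxy)-4,4,7a-trimethyl-2,4,5,6,7,7a-hexahydro-1-benzofuran-2-yl]but-2-en-1-ol
Conditions: LiBHEt3 (excess), THF, −78 to 0 °C
Reagents that add atoms: none
Why: the strongly nucleophilic borohydride should displace the primary triflate by SN2 (sulfonate reduction) to give the C18 methyl group without a radical or carbanion at C18, and the same reagent reduces the β,β-disubstituted enoate 1,2 to the allylic alcohol.

Step 16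
Reactants: 18 silyl ether
Product: 19 (2S,6R,7aR)-2-[(2E)-4-hydroxybut-2-en-2-yl]-4,4,7a-trimethyl-2,4,5,6,7,7a-hexahydro-1-benzofuran-6-ol
Conditions: Bu4NF, THF, rt
Reagents that add atoms: none
Why: fluoride desilylation under non-acidic conditions spares the doubly allylic C8–O bond.

Step 17
Reactants: 19 diol
Product: 20 (2E)-3-[(2S,7aR)-4,4,7a-trimethyl-6-oxo-2,4,5,6,7,7a-hexahydro-1-benzofuran-2-yl]but-2-enal
Conditions: Dess–Martin periodinane, NaHCO3, CH2Cl2, 0 °C to rt
Reagents that add atoms: none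
Why: buffered Dess–Martin oxidation should take both carbinols to the C3 ketone and the enal without base, so neither β-elimination of the ring oxygen nor deprotonation at C8 is triggered.

Step 18
Reactants: 20 keto enal
Product: 21 (2S,6S,7aR)-2-[(2E)-4-hydroxybut-2-en-2-yl]-4,4,7a-trimethyl-2,4,5,6,7,7a-hexahydro-1-benzofuran-6-ol
Conditions: LiBH(s-Bu)3, THF, −78 °C; then H2O
Reagents that add atoms: none
Why: the bulky hydride should attack the C3 ketone from the equatorial side, because the axial path is blocked by the syn-axial C1 methyl and C5 methyl groups (stereoselective ketone reduction), which gives the axial 3S alcohol cis to C18, while the β,β-disubstituted enal is reduced 1,2.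

Step 19
Reactants: 21 diol (3S)
Product: 22 (2E)-3-[(2S,6S,7aR)-6-hydroxy-4,4,7a-trimethyl-2,4,5,6,7,7a-hexahydro-1-benzofuran-2-yl]but-2-enal (furanoid C15 aldehyde)
Conditions: MnO2, CH2Cl2, rt
Reagents that add atoms: none
Why: MnO2 oxidises the allylic primary alcohol selectively and leaves the saturated C3 carbinol untouched.

Step 20
Reactants: 23 pseudoionone, (3E,5E)-6,10-dimethylundeca-3,5,9-trien-2-one
Product: 24 (4E,6E)-3,7,11-trimethyldodeca-1,4,6,10-tetraen-3-ol (racemic)
Conditions: CH2=CHMgBr, THF, 0 °C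
Reagents that add atoms: vinylmagnesium bromide, C=C[Mg]Br
Why: Grignard 1,2-addition to the dienone gives the tertiary vinyl carbinol, the classical C15 building block of the ψ end group.

Step 21
Reactants: 24 vinyl carbinol
Product: 25 [(2E,4E,6E)-3,7,11-trimethyldodeca-2,4,6,10-tetraen-1-yl]triphenylphosphonium bromide
Conditions: PPh3·HBr, MeOH, rt
Reagents that add atoms: triphenylphosphine hydrobromide, [Br-].c1ccc(cc1)[PH+](c1ccccc1)c1ccccc1
Why: ionisation of the tertiary allylic alcohol and capture of the delocalised cation by PPh3 at the primary terminus (allylic transposition) gives the conjugated salt, whose stereocentre-free allylic position makes the racemic carbinol irrelevant.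

Step 22
Reactants: 25 C15 phosphonium bromide; 26 (2E,4E,6E)-2,7-dimethylocta-2,4,6-trienedial
Product: 28 (2E,4E,6E,8E,10E,12E,14E)-2,7,11,15,19-pentamethylicosa-2,4,6,8,10,12,14,18-octaenal (C25 aldehyde), via C15 phosphorus ylide 27 (not isolated)
Conditions: NaOMe, MeOH/CH2Cl2, 0 °C to rt, 26 in excess; then heptane, 90 °C
Reagents that add atoms: none
Why: Wittig mono-olefination is favoured by the excess of dialdehyde and by the lower electrophilicity of the longer polyenal formed, and heating should equilibrate the new C11'=C12' bond to E.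

Step 23
Reactants: 28 C25 aldehyde
Product: 29 (2E,4E,6E,8E,10E,12E,14E)-2,7,11,15,19-pentamethylicosa-2,4,6,8,10,12,14,18-octaen-1-ol
Conditions: NaBH4, MeOH/THF, 0 °C
Reagents that add atoms: none
Why: borohydride reduces the polyenal 1,2 to the allylic alcohol.

Step 24
Reactants: 29 C25 alcohol
Product: 30 [(2E,4E,6E,8E,10E,12E,14E)-2,7,11,15,19-pentamethylicosa-2,4,6,8,10,12,14,18-octaen-1-yl]triphenylphosphonium bromide
Conditions: PPh3·HBr, MeOH/CH2Cl2, rt
Reagents that add atoms: triphenylphosphine hydrobromide, [Br-].c1ccc(cc1)[PH+](c1ccccc1)c1ccccc1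
Why: the polyenylic alcohol ionises readily and PPh3 captures the cation at the terminal carbon (phosphonium salt formation), which keeps all acid away from the furanoid fragment.

Step 25
Reactants: 30 C25 phosphonium bromide; 22 furanoid C15 aldehyde
Product: 32 (3S,5R,8S)-5,8-epoxy-5,8-dihydro-β,ψ-caroten-3-ol (target), via C25 phosphorus ylide 31 (not isolated)
Conditions: 1,2-epoxybutane, EtOH, 65 °C; then heptane, 90 °C
Reagents that add atoms: none
Why: in this Wittig reaction the epoxide takes up HBr and releases the ylide only in low concentration, so the medium stays nearly neutral and the C8–H γ to the aldehyde should survive; the free hydroxyl is tolerated, and heating should turn the 11Z portion into the all-E polyene.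

**Compound list**

1 | 3-chloro-3-methylbut-1-yne | C#CC(C)(C)Cl | starting material
2 | diethyl malonate | CCOC(=O)CC(=O)OCC | starting material
3 | diethyl 2-(2-methylbut-3-yn-2-yl)propanedioate | CCOC(=O)C(C(=O)OCC)C(C)(C)C#C | intermediate
4 | ethyl 3,3-dimethylpent-4-ynoate | CCOC(=O)CC(C)(C)C#C | intermediate
5 | 3,3-dimethylpent-4-ynal | O=CCC(C)(C)C#C | intermediate
6 | (4S)-6,6-dimethyloct-1-en-7-yn-4-ol | C=CC[C@H](O)CC(C)(C)C#C | intermediate
7 | tert-butyl{[(4S)-6,6-dimethyloct-1-en-7-yn-4-yl]oxy}dimethylsilane | C=CC[C@H](O[Si](C)(C)C(C)(C)C)CC(C)(C)C#C | intermediate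
8 | (4R)-4-(tert-butyldimethylsilyloxy)-6,6-dimethyloct-7-yne-1,2-diol, both C2 epimers (descriptor change from 7 by priority only) | OCC(O)C[C@H](O[Si](C)(C)C(C)(C)C)CC(C)(C)C#C | intermediate
9 | (4R)-4-(tert-butyldimethylsilyloxy)-2-hydroxy-6,6-dimethyloct-7-yn-1-yl bromoacetate, both C2 epimers | BrCC(=O)OCC(O)C[C@H](O[Si](C)(C)C(C)(C)C)CC(C)(C)C#C | intermediate
10 | (4R)-4-(tert-butyldimethylsilyloxy)-6,6-dimethyl-2-oxooct-7-yn-1-yl bromoacetate | BrCC(=O)OCC(=O)C[C@H](O[Si](C)(C)C(C)(C)C)CC(C)(C)C#C | intermediate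
11 | (4R)-4-(tert-butyldimethylsilyloxy)-6,6-dimethyl-2-oxooct-7-yn-1-yl diazoacetate (key-step precursor) | [N-]=[N+]=CC(=O)OCC(=O)C[C@H](O[Si](C)(C)C(C)(C)C)CC(C)(C)C#C | intermediate
12 | six-membered cyclic carbonyl ylide, 5-[(2R)-2-(tert-butyldimethylsilyloxy)-4,4-dimethylhex-5-yn-1-yl]-2-oxo-1,4-dioxin-4-ium-3-ide | O=C1[CH-][O+]=C(C[C@H](O[Si](C)(C)C(C)(C)C)CC(C)(C)C#C)CO1 | intermediate (not isolated)
13 | oxa-bridged tricyclic lactone, 3-(tert-butyldimethylsilyloxy)-5,5-dimethyl-10,12-dioxatricyclo[6.3.1.0(1,6)]dodec-6-en-9-one, carotenoid centres 3R,5R,8S (key-step product) | O=C1OC[C@@]23C[C@H](O[Si](C)(C)C(C)(C)C)CC(C)(C)C2=C[C@@H]1O3 | intermediate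
14 | (2S,6R,7aR)-6-(tert-butyldimethylsilyloxy)-7a-(hydroxymethyl)-N-methoxy-N,4,4-trimethyl-2,4,5,6,7,7a-hexahydro-1-benzofuran-2-carboxamide | CON(C)C(=O)[C@@H]1C=C2C(C)(C)C[C@@H](O[Si](C)(C)C(C)(C)C)C[C@@]2(CO)O1 | intermediate
15 | 1-[(2S,6R,7aR)-6-(tert-butyldimethylsilyloxy)-7a-(hydroxymethyl)-4,4-dimethyl-2,4,5,6,7,7a-hexahydro-1-benzofuran-2-yl]ethan-1-one | CC(=O)[C@@H]1C=C2C(C)(C)C[C@@H](O[Si](C)(C)C(C)(C)C)C[C@@]2(CO)O1 | intermediate
16 | ethyl (2E)-3-[(2S,6R,7aR)-6-(tert-butyldimethylsilyloxy)-7a-(hydroxymethyl)-4,4-dimethyl-2,4,5,6,7,7a-hexahydro-1-benzofuran-2-yl]but-2-enoate | CCOC(=O)/C=C(\C)[C@@H]1C=C2C(C)(C)C[C@@H](O[Si](C)(C)C(C)(C)C)C[C@@]2(CO)O1 | intermediate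
17 | ethyl (2E)-3-[(2S,6R,7aR)-6-(tert-butyldimethylsilyloxy)-4,4-dimethyl-7a-{[(trifluoromethanesulfonyl)oxy]methyl}-2,4,5,6,7,7a-hexahydro-1-benzofuran-2-yl]but-2-enoate | CCOC(=O)/C=C(\C)[C@@H]1C=C2C(C)(C)C[C@@H](O[Si](C)(C)C(C)(C)C)C[C@@]2(COS(=O)(=O)C(F)(F)F)O1 | intermediate
18 | (2E)-3-[(2S,6R,7aR)-6-(tert-butyldimethylsilyloxy)-4,4,7a-trimethyl-2,4,5,6,7,7a-hexahydro-1-benzofuran-2-yl]but-2-en-1-ol | OC/C=C(\C)[C@@H]1C=C2C(C)(C)C[C@@H](O[Si](C)(C)C(C)(C)C)C[C@@]2(C)O1 | intermediate
19 | (2S,6R,7aR)-2-[(2E)-4-hydroxybut-2-en-2-yl]-4,4,7a-trimethyl-2,4,5,6,7,7a-hexahydro-1-benzofuran-6-ol | OC/C=C(\C)[C@@H]1C=C2C(C)(C)C[C@@H](O)C[C@@]2(C)O1 | intermediate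
20 | (2E)-3-[(2S,7aR)-4,4,7a-trimethyl-6-oxo-2,4,5,6,7,7a-hexahydro-1-benzofuran-2-yl]but-2-enal | O=C/C=C(\C)[C@@H]1C=C2C(C)(C)CC(=O)C[C@@]2(C)O1 | intermediate
21 | (2S,6S,7aR)-2-[(2E)-4-hydroxybut-2-en-2-yl]-4,4,7a-trimethyl-2,4,5,6,7,7a-hexahydro-1-benzofuran-6-ol | OC/C=C(\C)[C@@H]1C=C2C(C)(C)C[C@H](O)C[C@@]2(C)O1 | intermediate
22 | (2E)-3-[(2S,6S,7aR)-6-hydroxy-4,4,7a-trimethyl-2,4,5,6,7,7a-hexahydro-1-benzofuran-2-yl]but-2-enal | O=C/C=C(\C)[C@@H]1C=C2C(C)(C)C[C@H](O)C[C@@]2(C)O1 | intermediate
23 | pseudoionone, (3E,5E)-6,10-dimethylundeca-3,5,9-trien-2-one | CC(C)=CCC/C(C)=C/C=C/C(C)=O | starting material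
24 | (4E,6E)-3,7,11-trimethyldodeca-1,4,6,10-tetraen-3-ol (racemic) | CC(C)=CCC/C(C)=C/C=C/C(C)(O)C=C | intermediate
25 | [(2E,4E,6E)-3,7,11-trimethyldodeca-2,4,6,10-tetraen-1-yl]triphenylphosphonium bromide | CC(C)=CCC/C(C)=C/C=C/C(C)=C/C[P+](c1ccccc1)(c1ccccc1)c1ccccc1.[Br-] | intermediate
26 | (2E,4E,6E)-2,7-dimethylocta-2,4,6-trienedial (C10 dialdehyde) | O=C/C(C)=C/C=C/C=C(C)/C=O | starting material
27 | C15 phosphorus ylide, [(2E,4E,6E)-3,7,11-trimethyldodeca-2,4,6,10-tetraen-1-ylidene]triphenylphosphorane | CC(C)=CCC/C(C)=C/C=C/C(C)=C/C=P(c1ccccc1)(c1ccccc1)c1ccccc1 | intermediate (not isolated)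
28 | (2E,4E,6E,8E,10E,12E,14E)-2,7,11,15,19-pentamethylicosa-2,4,6,8,10,12,14,18-octaenal | CC(C)=CCC/C(C)=C/C=C/C(C)=C/C=C/C(C)=C/C=C/C=C(C)/C=O | intermediate
29 | (2E,4E,6E,8E,10E,12E,14E)-2,7,11,15,19-pentamethylicosa-2,4,6,8,10,12,14,18-octaen-1-ol | CC(C)=CCC/C(C)=C/C=C/C(C)=C/C=C/C(C)=C/C=C/C=C(C)/CO | intermediate
30 | [(2E,4E,6E,8E,10E,12E,14E)-2,7,11,15,19-pentamethylicosa-2,4,6,8,10,12,14,18-octaen-1-yl]triphenylphosphonium bromide | CC(C)=CCC/C(C)=C/C=C/C(C)=C/C=C/C(C)=C/C=C/C=C(C)/C[P+](c1ccccc1)(c1ccccc1)c1ccccc1.[Br-] | intermediate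
31 | C25 phosphorus ylide, [(2E,4E,6E,8E,10E,12E,14E)-2,7,11,15,19-pentamethylicosa-2,4,6,8,10,12,14,18-octaen-1-ylidene]triphenylphosphorane | CC(C)=CCC/C(C)=C/C=C/C(C)=C/C=C/C(C)=C/C=C/C=C(C)/C=P(c1ccccc1)(c1ccccc1)c1ccccc1 | intermediate (not isolated)
32 | (3S,5R,8S)-5,8-epoxy-5,8-dihydro-β,ψ-caroten-3-ol | CC(C)=CCC/C(C)=C/C=C/C(C)=C/C=C/C(C)=C/C=C/C=C(C)/C=C/C=C(\C)[C@@H]1C=C2C(C)(C)C[C@H](O)C[C@@]2(C)O1 | target

**Step count**

Total steps: 25. Longest linear sequence: 20 (steps 1 to 19, then step 25); the C25 branch is steps 20 to 24.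

**Steps most likely to fail**

Step 10. The tether may close through a boat-like rather than a chair-like arrangement, so that the ylide is attacked on the face opposite to the one predicted and the silyloxy group ends trans to the oxygen bridge. The fallback sets out from 5 and returns at 21; it changes the relay from "3-epimer, then inversion" to "target C3 from the start". Allylation of 5 with the antipodal borane (+)-Ipc2B(allyl) would give (4R)-6,6-dimethyloct-1-en-7-yn-4-ol F1. The operations of steps 5 to 9 would then give silyl ether F2, diol F3, bromoacetate F4, keto ester F5 and diazo ester F6. With the reversed facial sense, the Rh2(OAc)4 cycloaddition of F6 would give the 3S,5R,8S lactone F7, in which C3 already has the configuration of the target. The operations of steps 11 to 13 would give Weinreb amide F8, methyl ketone F9 and enoate F10. Triflation would give triflate F11, which must be reduced at once at −78 °C with LiBHEt3 because the silyloxy group is now cis to C18, to give allylic alcohol F12. Desilylation of F12 with Bu4NF gives 21 directly, and steps 17 and 18 fall away.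

Step 15. The neopentyl triflate may ionise with participation of the C6=C7 double bond (homoallyl to cyclopropylcarbinyl shift), the hydride may attack at sulfur instead of carbon, or the enoate may be reduced in the conjugate sense. The fallback sets out from 16 and returns at 18, and removes the C18 oxygen through the aldehyde instead of a leaving group. Dess–Martin oxidation of 16 would give the non-enolisable aldehyde F13. Condensation with TsNHNH2 would give the tosylhydrazone F14. Reduction with catecholborane in CHCl3 at 0 °C, followed by NaOAc·3H2O at 60 °C, would lose sulfinate and N2 to give the C18-methyl enoate F15, and i-Bu2AlH in CH2Cl2 at −78 °C would then give 18.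

Step 25. The ylide may deprotonate C8, which is γ to the aldehyde, allylic and α to oxygen, with loss of the C8 configuration or opening of the dihydrofuran, and the E selectivity at C11=C12 may be incomplete. The fallback sets out from 29 and returns at 32, and replaces the Wittig by a Horner–Wadsworth–Emmons coupling. PBr3 and pyridine in Et2O at −20 °C would convert 29 into the allylic bromide F16. An Arbuzov reaction with P(OEt)3 would give the diethyl phosphonate F17. Its anion, preformed with NaN(SiMe3)2 in THF at −78 °C (two equivalents, one taken up by the hydroxyl of 22), would be combined with 22 at −78 °C to give 32 with higher E selectivity and only brief exposure of the aldehyde to base.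

Further compounds
F1 | step 10 | (4R)-6,6-dimethyloct-1-en-7-yn-4-ol | C=CC[C@@H](O)CC(C)(C)C#C
F2 | step 10 | tert-butyl{[(4R)-6,6-dimethyloct-1-en-7-yn-4-yl]oxy}dimethylsilane | C=CC[C@@H](O[Si](C)(C)C(C)(C)C)CC(C)(C)C#C
F3 | step 10 | (4S)-4-(tert-butyldimethylsilyloxy)-6,6-dimethyloct-7-yne-1,2-diol, both C2 epimers | OCC(O)C[C@@H](O[Si](C)(C)C(C)(C)C)CC(C)(C)C#C
F4 | step 10 | (4S)-4-(tert-butyldimethylsilyloxy)-2-hydroxy-6,6-dimethyloct-7-yn-1-yl bromoacetate, both C2 epimers | BrCC(=O)OCC(O)C[C@@H](O[Si](C)(C)C(C)(C)C)CC(C)(C)C#C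
F5 | step 10 | (4S)-4-(tert-butyldimethylsilyloxy)-6,6-dimethyl-2-oxooct-7-yn-1-yl bromoacetate | BrCC(=O)OCC(=O)C[C@@H](O[Si](C)(C)C(C)(C)C)CC(C)(C)C#C
F6 | step 10 | (4S)-4-(tert-butyldimethylsilyloxy)-6,6-dimethyl-2-oxooct-7-yn-1-yl diazoacetate | [N-]=[N+]=CC(=O)OCC(=O)C[C@@H](O[Si](C)(C)C(C)(C)C)CC(C)(C)C#C
F7 | step 10 | oxa-bridged tricyclic lactone with the carotenoid centres 3S,5R,8S | O=C1OC[C@@]23C[C@@H](O[Si](C)(C)C(C)(C)C)CC(C)(C)C2=C[C@@H]1O3
F8 | step 10 | (2S,6S,7aR)-6-(tert-butyldimethylsilyloxy)-7a-(hydroxymethyl)-N-methoxy-N,4,4-trimethyl-2,4,5,6,7,7a-hexahydro-1-benzofuran-2-carboxamide | CON(C)C(=O)[C@@H]1C=C2C(C)(C)C[C@H](O[Si](C)(C)C(C)(C)C)C[C@@]2(CO)O1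
F9 | step 10 | 1-[(2S,6S,7aR)-6-(tert-butyldimethylsilyloxy)-7a-(hydroxymethyl)-4,4-dimethyl-2,4,5,6,7,7a-hexahydro-1-benzofuran-2-yl]ethan-1-one | CC(=O)[C@@H]1C=C2C(C)(C)C[C@H](O[Si](C)(C)C(C)(C)C)C[C@@]2(CO)O1
F10 | step 10 | ethyl (2E)-3-[(2S,6S,7aR)-6-(tert-butyldimethylsilyloxy)-7a-(hydroxymethyl)-4,4-dimethyl-2,4,5,6,7,7a-hexahydro-1-benzofuran-2-yl]but-2-enoate | CCOC(=O)/C=C(\C)[C@@H]1C=C2C(C)(C)C[C@H](O[Si](C)(C)C(C)(C)C)C[C@@]2(CO)O1
F11 | step 10 | ethyl (2E)-3-[(2S,6S,7aR)-6-(tert-butyldimethylsilyloxy)-4,4-dimethyl-7a-{[(trifluoromethanesulfonyl)oxy]methyl}-2,4,5,6,7,7a-hexahydro-1-benzofuran-2-yl]but-2-enoate | CCOC(=O)/C=C(\C)[C@@H]1C=C2C(C)(C)C[C@H](O[Si](C)(C)C(C)(C)C)C[C@@]2(COS(=O)(=O)C(F)(F)F)O1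
F12 | step 10 | (2E)-3-[(2S,6S,7aR)-6-(tert-butyldimethylsilyloxy)-4,4,7a-trimethyl-2,4,5,6,7,7a-hexahydro-1-benzofuran-2-yl]but-2-en-1-ol | OC/C=C(\C)[C@@H]1C=C2C(C)(C)C[C@H](O[Si](C)(C)C(C)(C)C)C[C@@]2(C)O1
F13 | step 15 | ethyl (2E)-3-[(2S,6R,7aR)-6-(tert-butyldimethylsilyloxy)-7a-formyl-4,4-dimethyl-2,4,5,6,7,7a-hexahydro-1-benzofuran-2-yl]but-2-enoate | CCOC(=O)/C=C(\C)[C@@H]1C=C2C(C)(C)C[C@@H](O[Si](C)(C)C(C)(C)C)C[C@@]2(C=O)O1
F14 | step 15 | p-toluenesulfonylhydrazone of F13 | CCOC(=O)/C=C(\C)[C@@H]1C=C2C(C)(C)C[C@@H](O[Si](C)(C)C(C)(C)C)C[C@@]2(C=NNS(=O)(=O)c3ccc(C)cc3)O1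
F15 | step 15 | ethyl (2E)-3-[(2S,6R,7aR)-6-(tert-butyldimethylsilyloxy)-4,4,7a-trimethyl-2,4,5,6,7,7a-hexahydro-1-benzofuran-2-yl]but-2-enoate | CCOC(=O)/C=C(\C)[C@@H]1C=C2C(C)(C)C[C@@H](O[Si](C)(C)C(C)(C)C)C[C@@]2(C)O1
F16 | step 25 | (2E,4E,6E,8E,10E,12E,14E)-1-bromo-2,7,11,15,19-pentamethylicosa-2,4,6,8,10,12,14,18-octaene | CC(C)=CCC/C(C)=C/C=C/C(C)=C/C=C/C(C)=C/C=C/C=C(C)/CBr
F17 | step 25 | diethyl [(2E,4E,6E,8E,10E,12E,14E)-2,7,11,15,19-pentamethylicosa-2,4,6,8,10,12,14,18-octaen-1-yl]phosphonate | CC(C)=CCC/C(C)=C/C=C/C(C)=C/C=C/C(C)=C/C=C/C=C(C)/CP(=O)(OCC)OCC
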